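The left-handed product outran the right-handed one in both earlier runs, and by a wider ratio in the colder run. A single-handed catalyst turned a racemic substrate with the partner into the two products. I wanted to know how the excess of left over right moved with temperature.

all flasks: catalyst 46 µM; added ligand 0.10 mM

| charge | left-handed substrate | right-handed substrate | partner | protic impurity | temperature | remark | time |
|---|---|---|---|---|---|---|---|
| autumn | 10 mM | 10 mM | 30 mM | 6 mM | 35 °C | run made earlier |  |
| winter | 40 mM | 40 mM | 30 mM | 6 mM | 85 °C | run made earlier |  |
| Saturday's | 20 mM | 20 mM | 30.0 mM | 6.00 mM | 70 °C |  | 1.5 h |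
| Wednesday's | 20 mM | 20 mM | 30.0 mM | 6.00 mM | 100 °C |  | 1.5 h |
| Monday's | 20 mM | 20 mM | 30.0 mM | 6.00 mM | 40 °C |  | 1.5 h |
| Friday's | 20 mM | 20 mM | 30.0 mM | 6.00 mM | 130 °C |  | 1.5 h |

- autumn (time / h: left-handed product / %, right-handed product / %): 2.00: 1.4, 0; 4.00: 2.5, 1.1; 5.00: 2.1, 0.5; 8.00: 3.1, 0.1; 12.0: 6.6, 1.0
- winter (time / min: left-handed product / %, right-handed product / %): 10.0: 1.0, 0.8; 20.0: 2.4, 0.6; 25.0: 1.7, 1.2; 40.0: 3.7, 1.4; 60.0: 4.6, 2.2

(each reading ± 0.5 percentage points)

- catalyst is single-handed; left-handed substrate and right-handed substrate are mirror images of each other, charged as a racemate, each of them at the stated concentration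
- the numbers in the tables scatter by 0.5 percentage points (one standard deviation)
- an excess is below zero if the other one leads

* the flask that comes out highest in excess of left-handed product over right-handed product, or "all alike" when all lie within 1.5 percentage points (Saturday's / Wednesday's / Monday's / Friday's / all alike)
* excess of left-handed product over right-handed product at the end, Saturday's
* excess of left-handed product over right-handed product at the end, Wednesday's
* excess of left-handed product over right-handed product at the end, Monday's
* excess of left-handed product over right-handed product at the end, Friday's

I ranked the last readings as rates, in fractions of the substrates charged. The winter left-handed product came fastest at 0.0460 h⁻¹, then winter right-handed at 0.0220 h⁻¹, autumn left-handed at 0.00550 h⁻¹, and autumn right-handed slowest at 8.33 × 10⁻⁴ h⁻¹. As read, the winter run had turned 6.80% of its substrates at its last reading, so I treated conversion there as small. I assumed each step ran in proportion to its own substrate, with partner and catalyst shared, so those two cancel in the ratio of the rates. At small conversion of equal charges, the excess is then s minus one over s plus one, where s is that ratio.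

Summed readings gave s as 5.81 in the autumn run and 2.16 in the winter run, an energy gap of 18.2 kJ mol⁻¹ as read. But the autumn right-handed readings scatter by 0.5 percentage points and stand no higher than 1.1%, so I held this gap loosely. It gave excesses of 67.7% for Monday's, 47.7% for Saturday's and 25.7% for Wednesday's. For Friday's, the selectivity factor, the ratio of left-handed to right-handed rate at that temperature, came to 1.09, an excess of 4.49%.

The forecast, close to my figures but not equal to them, gave 70% for Monday's, 48% for Saturday's, 23% for Wednesday's and 2% for Friday's, and said “The coldest flask, Monday's, comes out highest.”

The flasks gave 73.7% for Monday's, 59.2% for Saturday's, 42.2% for Wednesday's and 24.8% for Friday's, so Monday's stood highest.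

    partner + catalyst + left-handed substrate → catalyst + left-handed product (k = 2900 M⁻² min⁻¹, Ea = 41.0 kJ mol⁻¹)
    partner + catalyst + right-handed substrate → catalyst + right-handed product (k = 1100 M⁻² min⁻¹, Ea = 56.0 kJ mol⁻¹)
    catalyst + added ligand ⇌ idle complex, settled at all times (K = 2100 M⁻¹, ΔH = −14.0 kJ mol⁻¹)
    partner + protic impurity → quenched reagent (k = 1.10 M⁻¹ min⁻¹, Ea = 67.0 kJ mol⁻¹)
    (constants at 100 °C)

Friday's flask kept 62% of its left-handed substrate and 77% of its right-handed, and the ratio of the logarithms of those remainders, which is the selectivity factor when each substrate goes in proportion to itself, is 1.84, more than my 1.09. The neighbour charged with 75 mM of partner stood at Friday's 130 °C and kept 23% of its left-handed substrate. On that remainder my 1.09 gives an excess of 2.05% and Friday's 1.84 gives 16.7%, while the flask gave 16.6%.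

All runs are calculated with made-up constants, noise included.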